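The readings are calculated from invented constants; scatter was added.

Alder, larch and oak share one charge of starting material, one held gas phase and one time, and they differ in c(protic impurity).

common to all: starting material 0.18 M; gas phase 14 mM (held)
- Saturday's: protic impurity 0.26 M; run made earlier
- Monday's: protic impurity 1.5 M; run made earlier
- alder: protic impurity 0.180 M; time 25 min
- larch: protic impurity 0.450 M; time 25 min
- oak: protic impurity 1.10 M; time 25 min

| run | time / min | target / % |
|---|---|---|
| Saturday's | 1.33 | 3 |
| Saturday's | 2.00 | 7 |
| Saturday's | 3.00 | 12 |
| Saturday's | 5.00 | 14 |
| Saturday's | 8.00 | 17 |
| Saturday's | 12.0 | 18 |
| Saturday's | 20.0 | 12 |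
| Monday's | 2.50 | 2 |
| Monday's | 5.00 | 5 |
| Monday's | 8.00 | 3 |
| Monday's | 10.0 | 3 |
| Monday's | 12.0 | 3 |
| Monday's | 15.0 | 3 |
| Monday's | 20.0 | 3 |

(standard deviation of a reading: 1.5 percentage points)

- at the start none of the gas is dissolved
- reactions considered so far: gas phase <-> dissolved gas; starting material + dissolved gas -> target; starting material + protic impurity -> quenched substrate; target <-> isomer of the product

1. which of the two there is more of at the end, alder (isomer of the product / target)
2. which of the two there is more of at the end, larch (isomer of the product / target)
3. which of the two there is more of at the end, oak (isomer of the product / target)
4. amount of target at the end, in percent of the starting material charged, alder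
5. amount of target at the end, in percent of the starting material charged, larch
6. amount of target at the end, in percent of the starting material charged, oak

Turn the question round: what would target need in order to end ahead of isomer of the product? Net target lost after the peak has gone to isomer. So after one loss half-life past the peak, the isomer made since the peak has caught up with the target left, and isomer formed before the peak comes on top. Ending under one loss half-life past the peak is therefore needed for target to lead, but it does not by itself put target ahead.

Saturday's readings fall from 18 % at 12.0 min to 12 % at 20.0 min, which gives 13.7 min. This is the loss half-life, the time in which target past its peak halves net. It is a rough reading, with 1.5 percentage points of scatter on each point.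

Taking Saturday's peak time for alder, the end of alder stands 0.951 loss half-lives past the peak, just under the line. But isomer has already formed before the peak, so the reckoning here puts isomer ahead. Saturday's peak carried over gives 9.31 % target in alder. That is a low figure, since alder holds less protic impurity than Saturday's run.

Monday's reading peaks at 5.00 min, which puts the end 1.46 loss half-lives on, over the line. Oak sits nearer Monday's run and larch lies between, so isomer leads there too.

The forecast gives target 17 % in alder (12 % to 22 %), 9 % in larch and 4 % in oak, “with isomer slightly ahead in each”. For alder the reckoning here stands lower than the forecast.

Alder ends at 11.4 % target and 36.6 % isomer, larch at 4.39 % and 21.0 %, oak at 1.39 % and 9.02 %.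

    gas phase ⇌ dissolved gas, rate k1*(csat - [dissolved gas]) (kL = 0.0350 s⁻¹)
    starting material + dissolved gas → target (k = 0.0990 M⁻¹ s⁻¹)
    starting material + protic impurity → quenched substrate (k = 0.00800 M⁻¹ s⁻¹)
    target ⇌ isomer of the product (K = 20.0, k = 0.00170 s⁻¹)

Counted with 13.7 min from the stand at 12.5 min, alder's 19.5 % target becomes 10.4 % against 11.4 %, and larch's 10.9 % becomes 5.76 % against 4.39 %. In alder the relaxation half-life of target and isomer, 6.47 min, is short against the 25 min, a passage from kinetic towards thermodynamic control. At the asked time alder makes target at 0.353 of the rate at which it is used up.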